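The flask is booked in coupling partner, taken as the limiting reagent, charged below the starting material.

| flask | starting material | coupling partner | second substrate | third substrate | remark | time |
|---|---|---|---|---|---|---|
| south | 0.050 M | 0.70 equiv | 5 equiv | 0.70 equiv | run made earlier |  |
| south-east | 0.050 M | 0.70 equiv | 5 equiv | 1.1 equiv | run made earlier |  |
| flask | 0.050 M | 0.700 equiv | 5.00 equiv | 0.500 equiv |  | 12 min |

south run (percent of the starting material charged)

| time / min | target / % | over-reaction product A / % | starting material / % |
|---|---|---|---|
| 2.00 | 8 | 10 | 83 |
| 4.00 | 5 | 19 | 75 |
| 6.00 | 3 | 28 | 71 |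
| 8.00 | 3 | 32 | 67 |
| 10.0 | 0 | 38 | 64 |
| 12.0 | 0 | 39 | 62 |

south-east run (percent of the starting material charged)

| time / min | target / % | over-reaction product A / % | starting material / % |
|---|---|---|---|
| 2.00 | 7 | 10 | 83 |
| 4.00 | 4 | 18 | 75 |
| 6.00 | 4 | 27 | 68 |
| 8.00 | 2 | 34 | 63 |
| 10.0 | 2 | 39 | 62 |
| 12.0 | 0 | 39 | 60 |

- concentration of target at 12 min, in M
- concentration of over-reaction product A at 12 min, in M
- concentration of starting material at 12 min, in M



In the south run, target reads 8 % at 2.00 min and 0 % at 12.0 min, while over-reaction product A climbs to 39 %. The final readings of target, product A and starting material sum to 101 % of the charge, so target and product A are entered as one line. Raising third substrate to 1.1 equiv in the south-east run shifts the final starting material by 2 percentage points, against a scatter of 1.5 points.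

The south run gives 0.557 as the take-up u, the moles of starting material found as target plus product A at 12 min per mole of coupling partner charged. The reckoning here carries u to the flask, assuming that 0.500 equiv of third substrate, below both runs, behaves like them. Of 0.0350 M coupling partner, 0.0195 M enters the target and product A line, and 0.0155 M stands as an open entry, for which the south and south-east runs print no column. The entry for c(starting material) then closes at 0.0305 M.

The forecast gives c(target) 5.000 × 10⁻⁴ M, c(over-reaction product A) 0.019 M and c(starting material) 0.0305 M, reading a cap “with about 2 equiv used per over-reaction product”. The reckoning here assumes no such stoichiometry.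

The flask gives c(target) 5.59 × 10⁻⁴ M, c(over-reaction product A) 0.0193 M and c(starting material) 0.0301 M, inside the forecast's ranges.

    starting material + coupling partner → target (k = 2.97 L mol⁻¹ min⁻¹)
    second substrate + coupling partner → second product (k = 0.234 L mol⁻¹ min⁻¹)
    third substrate + coupling partner → third product (k = 0.163 L mol⁻¹ min⁻¹)
    target → over-reaction product A (k = 0.912 min⁻¹)
    target → over-reaction product B (k = 1.99 × 10⁻⁴ min⁻¹)

This flask's own take-up is 0.568 against u of 0.557, and at 12 min its open entry holds second product at 0.00979 M, third product at 6.86 × 10⁻⁴ M and 13 % of the coupling partner charged, still unused. At 12.0 min in this flask, the step to target uses coupling partner at 1.6 times the rate of the step to second product. In the neighbour flask with 1.20 equiv of coupling partner, u points to 0.0334 M of target plus product A, and that flask holds 0.0304 M.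

Readings and results are calculated on assumed constants.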